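**Plan**

- Cuts, with locants of the chondrillin chain (C1 = ester carbon): the dioxine O–C3 bond (peroxide SN2 at a β-lactone carbon), the O–C6 bond (H2O2 for OMe at a dimethyl ketal), C1–C2 and C1–O of the lactone (CO into an oxirane), C3–C4 (acetylide acylation) and C5–C6 (acid chloride alkynylation).
- Enabling feature: O–C3–C2–C1(=O) of the target is an oxetan-2-one opened at its C3–O bond, and C1 is CO inserted into the CH2–O bond of a terminal oxirane whose CH carbon is C3.
- Forward order: C5–C6, ketal, C3–C4; then oxirane (step 6), oxetan-2-one (step 7), alkyne to (Z)-alkene, hydroperoxy ketal, 1,2-dioxine (step 10), C6 equilibration and separation (step 11).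
- Stereochemistry: C3 comes from transfer hydrogenation with RuCl[(S,S)-TsDPEN](p-cymene) (step 5), is untouched by epoxide closure and carbonylation, and is inverted once by the peroxide closure to 3R. C6 forms without control; step 11 equilibrates it, isolates the 6S epimer and returns the 6R epimer.

Key step: step 7

Remark: it is assumed that in the transfer hydrogenation the alkynyl group of 9 sits where the aryl group of an aryl ketone would; compounds 15, 16 and 17 are pairs of C6 epimers, drawn without configuration at that carbon.

**Route**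

Step 1
Reactants: 1 heptadecanoyl chloride; 2 trimethylsilylacetylene
Product: 3 1-(trimethylsilyl)nonadec-1-yn-3-one
Conditions: PdCl2(PPh3)2 (2 mol %), CuI (4 mol %), Et3N (1.2 equiv), THF, rt
Reagents that add atoms: none
Why: Acyl Sonogashira coupling, in which the copper acetylide transfers the alkynyl group to the acylpalladium chloride and reductive elimination gives the ynone; the small excess of amine at room temperature should keep ketene formation minor, and the silyl group blocks conjugate addition.

Step 2
Reactants: 3 1-(trimethylsilyl)nonadec-1-yn-3-one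
Product: 4 (3,3-dimethoxynonadec-1-yn-1-yl)trimethylsilane
Conditions: MeOSiMe3 (2.5 equiv), TMSOTf (5 mol %), CH2Cl2, −78 → −20 °C; pyridine quench
Reagents that add atoms: methoxytrimethylsilane, CO[Si](C)(C)C
Why: Noyori ketalisation under aprotic conditions, driven by formation of (Me3Si)2O, should convert the ynone carbonyl to the dimethyl ketal without the conjugate addition of methanol that protic acid can cause.

Step 3
Reactants: 4 (3,3-dimethoxynonadec-1-yn-1-yl)trimethylsilane
Product: 5 3,3-dimethoxynonadec-1-yne
Conditions: K2CO3 (0.2 equiv), MeOH, rt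
Reagents that add atoms: none
Why: Base-catalysed methanolysis of the alkynyl C–Si bond (protodesilylation) frees the terminal alkyne, and the ketal is inert to base.

Step 4
Reactants: 5 3,3-dimethoxynonadec-1-yne; 6 2-chloro-N-methoxy-N-methylacetamide
Product: 9 1-chloro-5,5-dimethoxyhenicos-3-yn-2-one, via lithium acetylide 7 (not isolated), via tetrahedral lithium adduct 8 (not isolated)
Conditions: n-BuLi (1.0 equiv), THF, −78 °C; 6 (1.1 equiv), −78 → −40 °C; AcOH (1.2 equiv), −78 → 0 °C
Reagents that add atoms: none
Why: Weinreb ketone synthesis, in which the chelated tetrahedral adduct survives until the acidic quench so that the acetylide adds only once; the quench also protonates the released N,O-dimethylhydroxylamine, which could otherwise add to the ynone.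

Step 5
Reactants: 9 1-chloro-5,5-dimethoxyhenicos-3-yn-2-one
Product: 10 (2R)-1-chloro-5,5-dimethoxyhenicos-3-yn-2-ol
Conditions: RuCl[(S,S)-TsDPEN](p-cymene) (1 mol %), HCO2Na (5 equiv), n-Bu4NCl (10 mol %), H2O/EtOAc, rt
Reagents that add atoms: none
Why: Noyori asymmetric transfer hydrogenation of an alkynyl ketone under near-neutral formate conditions that spare the ketal and the α-chloro ketone; with the alkynyl group beside the arene ligand the (S,S) catalyst should deliver hydride to the face that gives the 2R chlorohydrin (R because CH2Cl outranks the alkynyl group), and the sense is to be confirmed by Mosher ester analysis.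

Step 6
Reactants: 10 (2R)-1-chloro-5,5-dimethoxyhenicos-3-yn-2-ol
Product: 11 (2R)-2-(3,3-dimethoxynonadec-1-yn-1-yl)oxirane
Conditions: K2CO3 (1.5 equiv), MeOH, 0 °C → rt
Reagents that add atoms: none
Why: Intramolecular Williamson etherification (3-exo-tet) of the chlorohydrin alkoxide at the CH2Cl carbon closes the oxirane without touching the carbinol centre, so the 2R configuration is kept.

Step 7
Reactants: 11 (2R)-2-(3,3-dimethoxynonadec-1-yn-1-yl)oxirane; 12 carbon monoxide
Product: 13 (4S)-4-(3,3-dimethoxynonadec-1-yn-1-yl)oxetan-2-one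
Conditions: [(salph)Al(THF)2][Co(CO)4] (5 mol %; salph = N,N′-bis(3,5-di-tert-butylsalicylidene)-1,2-phenylenediamine dianion), CO (60 bar), DME, 50 °C
Reagents that add atoms: none
Why: Coordination of the oxirane oxygen to aluminium lets the cobaltate displace it at the terminal CH2 (SN2), the alkylcobalt tetracarbonyl takes up CO by migratory insertion, and the aluminium-bound alkoxide adds to the acylcobalt and expels Co(CO)4−, which forms the C2–C1 and C1–O bonds. The closest known reaction is the ring-expanding carbonylation of terminal alkyl-substituted epoxides to β-lactones by Lewis acid/Co(CO)4− ion pairs. The oxetan-2-one closes in the 4-exo-trig mode by attack of the alkoxide oxygen on the acyl carbon. No stereocentre is created, since the C–O bond at the carbinol carbon is never broken, so (2R)-11 should give (4S)-13 with retention (the descriptor changes only because the CH2 group drops in CIP rank). The step needs attack at CH2 and not at the propargylic carbon or, in the SN2′ sense, at the distal alkyne carbon; the first is favoured sterically and because an alkynyl group stabilises positive charge poorly, and the second is blocked by the adjacent quaternary ketal carbon. The donor solvent DME competes for the Lewis acid and should keep the ketal a spectator.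

Step 8
Reactants: 13 (4S)-4-(3,3-dimethoxynonadec-1-yn-1-yl)oxetan-2-one
Product: 14 (4S)-4-[(1Z)-3,3-dimethoxynonadec-1-en-1-yl]oxetan-2-one
Conditions: H2 (1 atm), Pd/CaCO3 poisoned with Pb(OAc)2 (Lindlar catalyst), quinoline, EtOAc, 0 °C, stopped after 1 equiv H2
Reagents that add atoms: none
Why: Lindlar semi-hydrogenation adds H2 syn to the alkyne and should give the (Z)-alkene that brings C6 and C3 to the same side, with quinoline and the limited H2 uptake guarding against over-reduction and hydrogenolysis of the now allylic C–O bond.

Step 9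
Reactants: 14 (4S)-4-[(1Z)-3,3-dimethoxynonadec-1-en-1-yl]oxetan-2-one
Product: 15 (4S)-4-[(1Z)-3-hydroperoxy-3-methoxynonadec-1-en-1-yl]oxetan-2-one (both epimers at the hydroperoxy ketal carbon)
Conditions: anhydrous H2O2 in Et2O (3 equiv), camphorsulfonic acid (5 mol %), Et2O, −20 → 0 °C; solid NaHCO3; used at once
Reagents that add atoms: hydrogen peroxide, OO
Why: Acid-catalysed perketal exchange, in which the allylic dimethyl ketal ionises to its oxocarbenium ion and H2O2 adds at the same carbon, should replace one methoxy group by OOH and give both C6 epimers because the distant C3 centre cannot discriminate; the weak acid and low temperature are chosen to stop at mono-exchange and to preserve the (Z)-alkene and the lactone, whose acylated oxygen cannot close onto C6 as a free C3 hydroxyl would.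

Step 10
Reactants: 15 (4S)-4-[(1Z)-3-hydroperoxy-3-methoxynonadec-1-en-1-yl]oxetan-2-one (both C6 epimers)
Product: 17 methyl 2-[(3R)-6-hexadecyl-6-methoxy-3,6-dihydro-1,2-dioxin-3-yl]acetate (both C6 epimers), via dioxine acetic acid 16 (not isolated)
Conditions: Cs2CO3 (1.05 equiv), DMF (0.005 M), 0 °C; 0.1 M aq. HCl to pH 4, Et2O, 0 °C; CH2N2, Et2O, 0 °C
Reagents that add atoms: diazomethane, C=[N+]=[N-]
Why: Proposed new method: the cesium alkylperoxide on C6, held next to C3 by the (Z)-alkene, should displace the lactone carboxylate at the strained allylic C3–O bond by intramolecular SN2 (6-exo-tet) with inversion to give the 3R dioxine, the carbonyl carbon being out of reach because attack there would close an eight-membered perester; the closest known reactions are the base-mediated intramolecular alkylation of hydroperoxy ketals by secondary sulfonates and epoxides and the alkyl–oxygen opening of β-lactones at C4 by carboxylates and phenoxides with inversion; C6 is not touched, so both epimers of 15 close, and the freed acid 16, methylated by diazomethane without base, should give ester 17 as the same pair of C6 epimers.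

Step 11
Reactants: 17 methyl 2-[(3R)-6-hexadecyl-6-methoxy-3,6-dihydro-1,2-dioxin-3-yl]acetate (both C6 epimers)
Product: 18 chondrillin (methyl 2-[(3R,6S)-6-hexadecyl-6-methoxy-3,6-dihydro-1,2-dioxin-3-yl]acetate)
Conditions: camphorsulfonic acid (10 mol %), MeOH, 0 °C → rt; solid NaHCO3; SiO2 chromatography; recovered 6R epimer returned to the same conditions
Reagents that add atoms: methanol, CO
Why: Acid-catalysed ketal exchange (anomerisation of a mixed peroxy ketal), in which loss of methanol from C6 gives the ring peroxycarbenium ion and methanol is recaptured from either face, should interconvert the two C6 epimers while C3 takes no part and stays R, so that chromatography delivers the 6S compound 18 and repeated passes of the 6R epimer funnel the material into it.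

**Compound list**

1 | heptadecanoyl chloride | CCCCCCCCCCCCCCCCC(=O)Cl | starting material
2 | trimethylsilylacetylene | C[Si](C)(C)C#C | starting material
3 | 1-(trimethylsilyl)nonadec-1-yn-3-one | CCCCCCCCCCCCCCCCC(=O)C#C[Si](C)(C)C | intermediate
4 | (3,3-dimethoxynonadec-1-yn-1-yl)trimethylsilane | CCCCCCCCCCCCCCCCC(OC)(OC)C#C[Si](C)(C)C | intermediate
5 | 3,3-dimethoxynonadec-1-yne | CCCCCCCCCCCCCCCCC(OC)(OC)C#C | intermediate
6 | 2-chloro-N-methoxy-N-methylacetamide | CON(C)C(=O)CCl | starting material
7 | (3,3-dimethoxynonadec-1-yn-1-yl)lithium (formed in the flask) | CCCCCCCCCCCCCCCCC(OC)(OC)C#C[Li] | intermediate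
8 | lithium 1-chloro-5,5-dimethoxy-2-[methoxy(methyl)amino]henicos-3-yn-2-olate (formed in the flask) | CCCCCCCCCCCCCCCCC(OC)(OC)C#CC(O[Li])(CCl)N(C)OC | intermediate
9 | 1-chloro-5,5-dimethoxyhenicos-3-yn-2-one | CCCCCCCCCCCCCCCCC(OC)(OC)C#CC(=O)CCl | intermediate
10 | (2R)-1-chloro-5,5-dimethoxyhenicos-3-yn-2-ol | CCCCCCCCCCCCCCCCC(OC)(OC)C#C[C@@H](O)CCl | intermediate
11 | (2R)-2-(3,3-dimethoxynonadec-1-yn-1-yl)oxirane | CCCCCCCCCCCCCCCCC(OC)(OC)C#C[C@@H]1CO1 | intermediate
12 | carbon monoxide | [C-]#[O+] | starting material
13 | (4S)-4-(3,3-dimethoxynonadec-1-yn-1-yl)oxetan-2-one | CCCCCCCCCCCCCCCCC(OC)(OC)C#C[C@@H]1CC(=O)O1 | intermediate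
14 | (4S)-4-[(1Z)-3,3-dimethoxynonadec-1-en-1-yl]oxetan-2-one | CCCCCCCCCCCCCCCCC(OC)(OC)/C=C\[C@@H]1CC(=O)O1 | intermediate
15 | (4S)-4-[(1Z)-3-hydroperoxy-3-methoxynonadec-1-en-1-yl]oxetan-2-one (both epimers at the hydroperoxy ketal carbon) | CCCCCCCCCCCCCCCCC(OC)(OO)/C=C\[C@@H]1CC(=O)O1 | intermediate
16 | 2-[(3R)-6-hexadecyl-6-methoxy-3,6-dihydro-1,2-dioxin-3-yl]acetic acid (C6 epimer pair, formed in the flask) | CCCCCCCCCCCCCCCCC1(OC)C=C[C@@H](CC(=O)O)OO1 | intermediate
17 | methyl 2-[(3R)-6-hexadecyl-6-methoxy-3,6-dihydro-1,2-dioxin-3-yl]acetate (C6 epimer pair) | CCCCCCCCCCCCCCCCC1(OC)C=C[C@@H](CC(=O)OC)OO1 | intermediate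
18 | chondrillin, methyl 2-[(3R,6S)-6-hexadecyl-6-methoxy-3,6-dihydro-1,2-dioxin-3-yl]acetate | CCCCCCCCCCCCCCCC[C@@]1(OC)C=C[C@@H](CC(=O)OC)OO1 | target

**Step count**

Total: 11 steps. Longest linear sequence: 11 steps (1 → 3 → 4 → 5 → 9 → 10 → 11 → 13 → 14 → 15 → 17 → 18).

**Steps most likely to fail**

1. Step 10 (peroxide ring closure). What may go wrong: the peroxide anion adds to the lactone carbonyl of a second molecule and gives perester oligomers instead of displacing at C3; the base removes a C2 proton and the lactone opens by β-elimination to the dienoic acid; or the dioxine formed is fragmented by base through loss of the C3 proton next to the O–O bond.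
Fallback, from 13 back to 16, using known reaction types only. LiBH4 (THF, 0 °C) would reduce lactone 13 to the diol (3S)-6,6-dimethoxydocos-4-yne-1,3-diol F1. Tosylation of the primary hydroxyl (TsCl, pyridine, 0 °C) would give the monotosylate (3S)-3-hydroxy-6,6-dimethoxydocos-4-yn-1-yl 4-methylbenzenesulfonate F2. KOtBu (THF) would then close the oxetane (2S)-2-(3,3-dimethoxynonadec-1-yn-1-yl)oxetane F3 by attack of the C3 alkoxide on C1, so C3 keeps its configuration. Semi-hydrogenation as in step 8 would give the (Z)-alkenyl oxetane (2S)-2-[(1Z)-3,3-dimethoxynonadec-1-en-1-yl]oxetane F4. Ethereal H2O2 with TMSOTf (Et2O, −78 → 0 °C) should open the activated oxetane at its allylic carbon with inversion to the hydroperoxide (3R,4Z)-3-hydroperoxy-6,6-dimethoxydocos-4-en-1-ol F5. F5 is not isolated and should close under the same acid onto the C6 ketal, with loss of methanol, to the dioxine alcohol 2-[(3R)-6-hexadecyl-6-methoxy-3,6-dihydro-1,2-dioxin-3-yl]ethanol F6 as a C6 epimer pair. Dess–Martin periodinane (NaHCO3, CH2Cl2) would give the aldehyde 2-[(3R)-6-hexadecyl-6-methoxy-3,6-dihydro-1,2-dioxin-3-yl]acetaldehyde F7, and Pinnick oxidation (NaClO2, NaH2PO4, 2-methyl-2-butene, t-BuOH/H2O) would lead to acid 16, which is methylated with diazomethane as in step 10 and then carried into step 11. The reaction types relied on are the Lewis-acid-mediated opening of oxetanes by H2O2 with inversion and the acid-catalysed closure of γ-hydroperoxy enone ketals to 3-alkoxy-1,2-dioxines.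

2. Step 7 (carbonylation). What may go wrong: the aluminium cation ionises the propargylic C–O bond or the ketal, which leads to rearrangement to carbonyl compounds and erosion of enantiopurity; the cobaltate attacks the alkyne in the SN2′ sense; or cobalt is tied up by the alkyne so that turnover stops.
Fallback, from 5 back to 13. The lithium acetylide of 5 (n-BuLi, THF, −78 °C) would be formylated with DMF and quenched into aqueous KH2PO4 to give the ynal 4,4-dimethoxyicos-2-ynal F8. A catalytic asymmetric ketene–aldehyde [2+2] cycloaddition would then build the lactone directly: acetyl chloride, i-Pr2NEt, LiClO4 and O-trimethylsilylquinine or O-trimethylsilylquinidine (the antipode that gives the 4S lactone), Et2O/CH2Cl2, −78 °C. This is the acyl halide–aldehyde cyclocondensation, and it would give 13 with C3 set by the alkaloid catalyst instead of by steps 4–7.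

3. Step 9 (hydroperoxide exchange). What may go wrong: the exchange runs past the mono-hydroperoxide and gives mixtures of ketal, hydroperoxy ketal and geminal bis-hydroperoxide; the (Z)-alkene isomerises slowly through the alkoxyallyl cation; or the acid opens the allylic lactone.
Fallback, from 14 back to 17. The exchange would be driven to completion instead of stopped halfway: Re2O7 (cat.) with 50 % aqueous H2O2 in MeCN at rt, a fast and mild known conversion of ketals to 1,1-dihydroperoxides, would give (4S)-4-[(1Z)-3,3-dihydroperoxynonadec-1-en-1-yl]oxetan-2-one F9. Closure under the conditions of step 10 (Cs2CO3, DMF, then acidification) would give 2-[(3R)-6-hexadecyl-6-hydroperoxy-3,6-dihydro-1,2-dioxin-3-yl]acetic acid F10, and diazomethane would give its methyl ester methyl 2-[(3R)-6-hexadecyl-6-hydroperoxy-3,6-dihydro-1,2-dioxin-3-yl]acetate F11. Camphorsulfonic acid in methanol, as in step 11, would then exchange the C6 hydroperoxy group for methoxy through the ring peroxycarbenium ion and give the epimer pair 17, from which step 11 continues.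

Further compounds
F1 | step 10 | (3S)-6,6-dimethoxydocos-4-yne-1,3-diol | CCCCCCCCCCCCCCCCC(OC)(OC)C#C[C@@H](O)CCO
F2 | step 10 | (3S)-3-hydroxy-6,6-dimethoxydocos-4-yn-1-yl 4-methylbenzenesulfonate | CCCCCCCCCCCCCCCCC(OC)(OC)C#C[C@@H](O)CCOS(=O)(=O)c1ccc(C)cc1
F3 | step 10 | (2S)-2-(3,3-dimethoxynonadec-1-yn-1-yl)oxetane | CCCCCCCCCCCCCCCCC(OC)(OC)C#C[C@@H]1CCO1
F4 | step 10 | (2S)-2-[(1Z)-3,3-dimethoxynonadec-1-en-1-yl]oxetane | CCCCCCCCCCCCCCCCC(OC)(OC)/C=C\[C@@H]1CCO1
F5 | step 10 | (3R,4Z)-3-hydroperoxy-6,6-dimethoxydocos-4-en-1-ol | CCCCCCCCCCCCCCCCC(OC)(OC)/C=C\[C@H](OO)CCO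
F6 | step 10 | 2-[(3R)-6-hexadecyl-6-methoxy-3,6-dihydro-1,2-dioxin-3-yl]ethanol (C6 epimer pair) | CCCCCCCCCCCCCCCCC1(OC)C=C[C@@H](CCO)OO1
F7 | step 10 | 2-[(3R)-6-hexadecyl-6-methoxy-3,6-dihydro-1,2-dioxin-3-yl]acetaldehyde (C6 epimer pair) | CCCCCCCCCCCCCCCCC1(OC)C=C[C@@H](CC=O)OO1
F8 | step 7 | 4,4-dimethoxyicos-2-ynal | CCCCCCCCCCCCCCCCC(OC)(OC)C#CC=O
F9 | step 9 | (4S)-4-[(1Z)-3,3-dihydroperoxynonadec-1-en-1-yl]oxetan-2-one | CCCCCCCCCCCCCCCCC(OO)(OO)/C=C\[C@@H]1CC(=O)O1
F10 | step 9 | 2-[(3R)-6-hexadecyl-6-hydroperoxy-3,6-dihydro-1,2-dioxin-3-yl]acetic acid (C6 epimer pair) | CCCCCCCCCCCCCCCCC1(OO)C=C[C@@H](CC(=O)O)OO1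
F11 | step 9 | methyl 2-[(3R)-6-hexadecyl-6-hydroperoxy-3,6-dihydro-1,2-dioxin-3-yl]acetate (C6 epimer pair) | CCCCCCCCCCCCCCCCC1(OO)C=C[C@@H](CC(=O)OC)OO1
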